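**Retrosynthetic overview**
- The depside is cut at the aryl ester bond between the ring A carbonyl carbon and O-4 of ring B. The ring B carboxyl travels as a benzyl ester that is removed in the last step.
- Structural feature that carries the plan: in ring B, and equally in ring A, the carboxyl carbon sits on C1 between oxygen-bearing C2 and pentyl-bearing C6, with the second oxygen on C4. The carboxyl carbon, C1 and C2 are the three carbons of a malonate. C3, C4, C5, C6 and the pentyl chain are the nine carbons of (E)-non-3-en-2-one.
- One carbocycle is closed once, by forming C1–C6 (conjugate addition) and C2–C3 (Claisen closure), and is then dehydrogenated to benzyl olivetolate.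
- This single arene is divided. One part is ring B as it stands. The other becomes the ring A acid by double O-methylation and debenzylation. No other ring is formed.

Key step: step 1

Remark: the target has no stereocentre. Compounds 3, 4 and 5 are racemates (one enantiomer is drawn), and 4 is written as one enol tautomer of the 2,4-dione.

**Route**

Step 1
Reactants: 1 dibenzyl malonate; 2 (E)-non-3-en-2-one
Product: 4 benzyl trans-2-hydroxy-4-oxo-6-pentylcyclohex-2-ene-1-carboxylate (racemic), via Michael adduct 3 (not isolated)
Conditions: NaOCH2Ph (1.0 M in BnOH, 1.1 equiv), THF, 0 °C → 65 °C; then H2O, MTBE wash (removes BnOH); 1 M HCl, 0 °C, pH 3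
Reagents that add atoms: none
Why: Benzyloxide deprotonates 1, the soft malonate enolate adds to the β-carbon of 2 (Michael addition, C1–C6 bond) to give 3, and after proton transfer the methyl-side ketone enolate attacks one benzyl ester carbonyl and expels benzyloxide (intramolecular Claisen, Dieckmann-type condensation, C2–C3 bond). The closest known reaction type is the Michael–Claisen annulation of dialkyl malonates with alk-3-en-2-ones to 6-alkyl-2,4-dioxocyclohexanecarboxylates. The ring closes in the 6-(enolendo)-exo-trig mode, which is favoured for six-membered rings. C6 is set without facial bias in the Michael step (racemate), and C1, an epimerisable β-keto ester carbon, should equilibrate under base so that ester and pentyl group are trans and both pseudo-equatorial. Only constitutional selectivity is needed: reversible malonate addition funnels material into the 1,4-adduct, and the methyl enolate closes a six-membered ring where the C5 methylene enolate could only close a four-membered one. Deprotonation of the acidic vinylogous acid 4 pulls all equilibria forward, and because the alkoxide matches the ester any transesterification is degenerate.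

Step 2
Reactants: 4 benzyl trans-2-hydroxy-4-oxo-6-pentylcyclohex-2-ene-1-carboxylate
Product: 6 benzyl 2,4-dihydroxy-6-pentylbenzoate (benzyl olivetolate), via 3-bromo enolone 5 (not isolated)
Conditions: CuBr2 (2.1 equiv), MeCN, rt → reflux, N2 sweep; then dilute aq. HCl wash
Reagents that add atoms: copper dibromide CuBr2, [Cu+2].[Br-].[Br-] (its bromine stands only in 5 and leaves again as HBr; 6 holds no atom of it)
Why: Divalent copper bromide brominates the enolised 1,3-dicarbonyl unit to 5, which on heating should lose HBr (1,4-elimination of H at C6 and Br at C3 through the bis-enol form) and reach the resorcylate, a bromination–dehydrobromination aromatisation known for cyclohexenones and dihydroresorcylates that also erases both stereocentres.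

Step 3
Reactants: 6 benzyl 2,4-dihydroxy-6-pentylbenzoate (one portion, about half); 7 iodomethane
Product: 8 benzyl 2,4-dimethoxy-6-pentylbenzoate
Conditions: MeI (5 equiv), K2CO3 (4 equiv), DMF, rt → 40 °C
Reagents that add atoms: iodomethane, CI
Why: In this Williamson ether synthesis the free 4-OH should be capped quickly and the hydrogen-bonded 2-OH on longer warming with excess MeI, while the benzyl ester is inert to carbonate.

Step 4
Reactants: 8 benzyl 2,4-dimethoxy-6-pentylbenzoate
Product: 9 2,4-dimethoxy-6-pentylbenzoic acid
Conditions: H2 (1 atm), 10% Pd/C, EtOAc, rt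
Reagents that add atoms: none
Why: Catalytic hydrogenolysis cleaves the benzylic C–O bond under neutral conditions and so frees a 2,6-disubstituted benzoic acid that would resist saponification, leaving the aryl methyl ethers untouched.

Step 5
Reactants: 9 2,4-dimethoxy-6-pentylbenzoic acid; 6 benzyl 2,4-dihydroxy-6-pentylbenzoate (second portion)
Product: 11 benzyl 4-[(2,4-dimethoxy-6-pentylbenzoyl)oxy]-2-hydroxy-6-pentylbenzoate, via mixed trifluoroacetic anhydride 10 (not isolated)
Conditions: (CF3CO)2O (4 equiv), toluene, 0 °C → rt
Reagents that add atoms: trifluoroacetic anhydride, O=C(OC(=O)C(F)(F)F)C(F)(F)F (its trifluoroacetyl group stands only in 10 and leaves again as trifluoroacetic acid; 11 holds no atom of it)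
Why: In this mixed-anhydride esterification, the classical depside coupling, the electron-rich and doubly ortho-substituted acyl group of 10 ionises easily towards an acylium ion and should acylate the free 4-OH of 6, because the 2-OH is held in a hydrogen bond to the neighbouring ester carbonyl and is shielded by it.

Step 6
Reactants: 11 benzyl 4-[(2,4-dimethoxy-6-pentylbenzoyl)oxy]-2-hydroxy-6-pentylbenzoate
Product: 12 4-[(2,4-dimethoxy-6-pentylbenzoyl)oxy]-2-hydroxy-6-pentylbenzoic acid (target)
Conditions: H2 (1 atm), 10% Pd/C, EtOAc, rt
Reagents that add atoms: none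
Why: Hydrogenolysis in a non-nucleophilic solvent should cleave only the benzylic C–O bond, since the aryl ester link of the depside, the phenol and the methyl ethers are not reduced and no alcohol is present to open the depside.

**Compound list**
1 | dibenzyl malonate (dibenzyl propanedioate) | O=C(CC(=O)OCc1ccccc1)OCc1ccccc1 | starting material
2 | (E)-non-3-en-2-one | CCCCC/C=C/C(C)=O | starting material
3 | dibenzyl 2-(2-oxononan-4-yl)propanedioate (racemic, not isolated) | CCCCC[C@H](CC(C)=O)C(C(=O)OCc1ccccc1)C(=O)OCc1ccccc1 | intermediate
4 | benzyl trans-2-hydroxy-4-oxo-6-pentylcyclohex-2-ene-1-carboxylate (racemic) | CCCCC[C@@H]1CC(=O)C=C(O)[C@H]1C(=O)OCc1ccccc1 | intermediate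
5 | benzyl trans-3-bromo-2-hydroxy-4-oxo-6-pentylcyclohex-2-ene-1-carboxylate (racemic, not isolated) | CCCCC[C@@H]1CC(=O)C(Br)=C(O)[C@H]1C(=O)OCc1ccccc1 | intermediate
6 | benzyl 2,4-dihydroxy-6-pentylbenzoate (benzyl olivetolate) | CCCCCc1cc(O)cc(O)c1C(=O)OCc1ccccc1 | intermediate
7 | iodomethane | CI | starting material
8 | benzyl 2,4-dimethoxy-6-pentylbenzoate | CCCCCc1cc(OC)cc(OC)c1C(=O)OCc1ccccc1 | intermediate
9 | 2,4-dimethoxy-6-pentylbenzoic acid | CCCCCc1cc(OC)cc(OC)c1C(=O)O | intermediate
10 | 2,4-dimethoxy-6-pentylbenzoic trifluoroacetic anhydride (not isolated) | CCCCCc1cc(OC)cc(OC)c1C(=O)OC(=O)C(F)(F)F | intermediate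
11 | benzyl 4-[(2,4-dimethoxy-6-pentylbenzoyl)oxy]-2-hydroxy-6-pentylbenzoate | CCCCCc1cc(OC(=O)c2c(CCCCC)cc(OC)cc2OC)cc(O)c1C(=O)OCc1ccccc1 | intermediate
12 | 4-[(2,4-dimethoxy-6-pentylbenzoyl)oxy]-2-hydroxy-6-pentylbenzoic acid | CCCCCc1cc(OC(=O)c2c(CCCCC)cc(OC)cc2OC)cc(O)c1C(=O)O | target

**Step count**
- Total step count: 6.
- Longest linear sequence: 6 (steps 1, 2, 3, 4, 5, 6). The second coupling partner 6 branches off after step 2.

**Steps most likely to fail**

**Step 2 (aromatisation).**
- What may go wrong: the electron-rich ring may be brominated further once the resorcylate has formed. The HBr released may also cleave the benzyl ester, and the free acid would then decarboxylate.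
- Fallback, from 4 back to 6, free of halogen and strong acid: 4 is silylated twice with Me3SiOTf and Et3N in CH2Cl2 at 0 °C. This should give benzyl 6-pentyl-2,4-bis(trimethylsilyloxy)cyclohexa-1,3-diene-1-carboxylate F1. DDQ in toluene at rt then takes hydride from C5 and a proton from C6 of this cyclohexadiene, giving benzyl 6-pentyl-2,4-bis(trimethylsilyloxy)benzoate F2. Dilute aqueous HCl in THF strips both silyl ethers and returns to 6.

**Step 1 (key annulation).**
- What may go wrong: the reaction may stall at the open Michael stage, or the adduct may undergo retro-Michael cleavage. The ester may also be lost to adventitious hydroxide while the product is separated from the high-boiling alcohol.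
- Fallback, from 2 back to 6, with the benzyl group installed late: 2 is annulated with dimethyl malonate and NaOMe in MeOH at reflux. This should pass through dimethyl 2-(2-oxononan-4-yl)propanedioate F3 to methyl trans-2-hydroxy-4-oxo-6-pentylcyclohex-2-ene-1-carboxylate F4.
- Br2 in DMF (0 °C, then 80 °C) should brominate F4 to methyl trans-3-bromo-2-hydroxy-4-oxo-6-pentylcyclohex-2-ene-1-carboxylate F5. Heating aromatises this to methyl 2,4-dihydroxy-6-pentylbenzoate F6, whose methyl ester is indifferent to HBr at that temperature.
- Aqueous KOH under N2 followed by cold acidification gives 2,4-dihydroxy-6-pentylbenzoic acid F7. BnBr with KHCO3 in DMF alkylates only the carboxylate and returns to 6.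

**Step 5 (depside coupling).**
- What may go wrong: acyl transfer from the hindered donor may be slow. The phenol may be trifluoroacetylated instead, or the activated ring may undergo C-acylation in the acidic medium.
- Fallback, from 9 back to 11, with an isolated acyl donor and a preformed phenoxide under basic conditions: 9 is converted with oxalyl chloride and catalytic DMF in CH2Cl2 into 2,4-dimethoxy-6-pentylbenzoyl chloride F8, which is freed of volatiles. Compound 6 is deprotonated with NaH (1.0 equiv) in THF at 0 °C at the more acidic, non-chelated 4-OH. This phenoxide is acylated by the chloride to return to 11.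

**Further compounds**
F1 | step 2 | benzyl 6-pentyl-2,4-bis(trimethylsilyloxy)cyclohexa-1,3-diene-1-carboxylate (racemic) | CCCCC[C@@H]1CC(O[Si](C)(C)C)=CC(O[Si](C)(C)C)=C1C(=O)OCc1ccccc1
F2 | step 2 | benzyl 6-pentyl-2,4-bis(trimethylsilyloxy)benzoate | CCCCCc1cc(O[Si](C)(C)C)cc(O[Si](C)(C)C)c1C(=O)OCc1ccccc1
F3 | step 1 | dimethyl 2-(2-oxononan-4-yl)propanedioate (racemic) | CCCCC[C@H](CC(C)=O)C(C(=O)OC)C(=O)OC
F4 | step 1 | methyl trans-2-hydroxy-4-oxo-6-pentylcyclohex-2-ene-1-carboxylate (racemic) | CCCCC[C@@H]1CC(=O)C=C(O)[C@H]1C(=O)OC
F5 | step 1 | methyl trans-3-bromo-2-hydroxy-4-oxo-6-pentylcyclohex-2-ene-1-carboxylate (racemic) | CCCCC[C@@H]1CC(=O)C(Br)=C(O)[C@H]1C(=O)OC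
F6 | step 1 | methyl 2,4-dihydroxy-6-pentylbenzoate | CCCCCc1cc(O)cc(O)c1C(=O)OC
F7 | step 1 | 2,4-dihydroxy-6-pentylbenzoic acid | CCCCCc1cc(O)cc(O)c1C(=O)O
F8 | step 5 | 2,4-dimethoxy-6-pentylbenzoyl chloride | CCCCCc1cc(OC)cc(OC)c1C(=O)Cl
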